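**Retrosynthetic overview**
1. C9–C10 (last bond): Negishi coupling of an (E)-vinyl iodide 1,2-dioxane with the alkenylzinc made from 1-phenylbut-2-yne.
2. C3–H and C6–CH3: both peroxide-bearing carbons are carried at the ketone oxidation level and set by axial hydride (C3) and axial methyl (C6, new reaction) delivery to peroxycarbenium ions, both relayed from the C4 methyl.
3. 1,2-Dioxane (the only ring made, step 5): cobalt/O2 oxidative ring expansion of a 2-silyloxycyclobutanol, inserting O2 into the strained C–C bond.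
4. Cyclobutanol: from 3-methylcyclobutanone by desymmetrising alkylation (sets C4), Rubottom oxidation, propargylation and carboalumination–iodination.

Assumption: the enantiomer of the lithium amide is chosen so that the (3R)-enolate is formed; compounds 12–14 are written without configuration at the peroxyketal carbons, which are mixtures that converge in steps 6 and 7.

**Step 1**
Reactants: 1 3-methylcyclobutan-1-one; 2 methyl bromoacetate
Product: 4 methyl 2-[(1S,2R)-2-methyl-4-oxocyclobutyl]acetate, via lithium enolate 3 (not isolated)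
Conditions: C2-symmetric Li bis(1-phenylethyl)amide (the enantiomer that delivers enolate 3; amine + n-BuLi), LiCl, THF, −100 °C; then 2, DMPU, −78 → −40 °C
Reagents that add atoms: none
Why: Desymmetrising enantioselective deprotonation of the prochiral ketone by a C2-symmetric chiral lithium amide (chiral-base enolisation) chooses one enantiotopic α-CH2 and so fixes the methyl-bearing carbon (the later C4, R), and the enolate is alkylated anti to that methyl (enolate alkylation).

**Step 2**
Reactants: 4 methyl 2-[(1S,2R)-2-methyl-4-oxocyclobutyl]acetate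
Product: 6 methyl 2-[(1S,2R)-2-methyl-4-oxo-1-[(triethylsilyl)oxy]cyclobutyl]acetate, via enol silane 5 (not isolated)
Conditions: Et3SiCl, NaI, Et3N, MeCN, 40 °C; then mCPBA, hexane/CH2Cl2, −15 °C → rt
Reagents that add atoms: chlorotriethylsilane CC[Si](Cl)(CC)CC; mCPBA OOC(=O)c1cccc(Cl)c1
Why: Equilibrating silylation with in situ Et3SiI gives the more substituted (thermodynamic) silyl enol ether and Rubottom oxidation (epoxidation anti to the neighbouring methyl, then 1,4-silyl shift) puts a silyloxy group on the ester-bearing carbon, whose configuration is irrelevant because this carbon becomes a planar peroxycarbenium ion in step 7.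

**Step 3**
Reactants: 6 methyl 2-[(1S,2R)-2-methyl-4-oxo-1-[(triethylsilyl)oxy]cyclobutyl]acetate; 7 3-bromoprop-1-yne
Product: 9 methyl 2-[(1S,2S,4R)-2-hydroxy-4-methyl-2-(prop-2-yn-1-yl)-1-[(triethylsilyl)oxy]cyclobutyl]acetate, via allenylzinc bromide 8 (not isolated)
Conditions: Zn dust, THF, 0 °C → rt; then H2O
Reagents that add atoms: none
Why: Zinc Barbier propargylation, in which allenylzinc bromide adds by SE2′ to the strained ketone to give the homopropargylic tertiary alcohol anti to the α-silyloxy group (polar Felkin–Anh), a carbinol centre that is destroyed again in step 5.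

**Step 4**
Reactants: 9 methyl 2-[(1S,2S,4R)-2-hydroxy-4-methyl-2-(prop-2-yn-1-yl)-1-[(triethylsilyl)oxy]cyclobutyl]acetate
Product: 11 methyl 2-[(1S,2S,4R)-2-hydroxy-2-[(2E)-3-iodo-2-methylprop-2-en-1-yl]-4-methyl-1-[(triethylsilyl)oxy]cyclobutyl]acetate, via alkenylalane 10 (not isolated)
Conditions: AlMe3 (3 equiv), Cp2ZrCl2 (25 mol%), CH2Cl2, −20 → 0 °C; then I2, THF, −30 °C; aqueous work-up
Reagents that add atoms: trimethylaluminium C[Al](C)C; iodine II
Why: Negishi zirconium-catalysed carboalumination adds methyl and aluminium syn across the terminal alkyne (methyl to the internal carbon) and iodinolysis with retention gives the (E)-vinyl iodide, the tertiary alcohol being masked in situ as its aluminium alkoxide.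

**Step 5**
Reactants: 11 methyl 2-[(1S,2S,4R)-2-hydroxy-2-[(2E)-3-iodo-2-methylprop-2-en-1-yl]-4-methyl-1-[(triethylsilyl)oxy]cyclobutyl]acetate
Product: 13 methyl 2-[(4R)-6-hydroxy-6-[(2E)-3-iodo-2-methylprop-2-en-1-yl]-4-methyl-3-[(triethylsilyl)oxy]-1,2-dioxan-3-yl]acetate, via hydroperoxy ketone 12 (not isolated)
Conditions: Co(acac)2 (10 mol%), O2 (1 atm), CH2Cl2, 25 °C
Reagents that add atoms: dioxygen O=O
Why: Cobalt-catalysed aerobic oxidative ring expansion of a tertiary cyclobutanol: the Co(III) alkoxide gives an alkoxy radical, strain-driven β-scission occurs towards the silyloxy-substituted tertiary carbon (the most stabilised radical), O2 is captured there and the hydroperoxide closes onto the new ketone, so O–O is inserted into the ring C–C bond and both peroxide carbons arrive as (hemi)ketals whose configuration need not be controlled.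

**Step 6**
Reactants: 13 methyl 2-[(4R)-6-hydroxy-6-[(2E)-3-iodo-2-methylprop-2-en-1-yl]-4-methyl-3-[(triethylsilyl)oxy]-1,2-dioxan-3-yl]acetate
Product: 14 methyl 2-[(4R,6R)-6-[(2E)-3-iodo-2-methylprop-2-en-1-yl]-4,6-dimethyl-3-[(triethylsilyl)oxy]-1,2-dioxan-3-yl]acetate
Conditions: Me2TiCl2 (2.5 equiv; from Me2Zn + TiCl4, CH2Cl2, −40 °C), CH2Cl2, −78 → −45 °C
Reagents that add atoms: dimethylzinc C[Zn]C
Why: Proposed new method: the hemiketal OH is exchanged onto titanium (loss of CH4), the Ti–O bond ionises to a cyclic tertiary peroxycarbenium ion and a non-basic, non-reducing Ti–CH3 delivers methyl along the axial trajectory of the half-chair in which the C4 methyl is pseudo-equatorial (attack on the other conformer would be 1,3-syn-axial to that methyl), so the new methyl ends axial and trans to the C4 methyl (6R) while the ester-deactivated silyl ketal at C3, which has no free OH to bind titanium, stays intact at −78 °C; the closest known reactions are the methylation of tertiary alcohols and ketals with Me2TiCl2 (Reetz) and the Lewis-acid allylation or reduction of 1,2-dioxan-3-ols through peroxycarbenium ions.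

**Step 7**
Reactants: 14 methyl 2-[(4R,6R)-6-[(2E)-3-iodo-2-methylprop-2-en-1-yl]-4,6-dimethyl-3-[(triethylsilyl)oxy]-1,2-dioxan-3-yl]acetate
Product: 15 methyl 2-[(3S,4R,6R)-6-[(2E)-3-iodo-2-methylprop-2-en-1-yl]-4,6-dimethyl-1,2-dioxan-3-yl]acetate
Conditions: Et3SiH (5 equiv), TMSOTf (1.1 equiv), CH2Cl2, −78 → −20 °C
Reagents that add atoms: none
Why: Ionic reduction of a peroxycarbenium ion (TMSOTf ionises the silyl peroxyketal, Et3SiH traps it, as in the reduction of ester-substituted hemiketals to C-glycosides): with the ring locked (4-methyl and 6-side chain equatorial, 6-methyl axial) hydride adds axially, which places CH2CO2Me equatorial and trans to the C4 methyl (3S), and hydride capture outruns proton loss towards C4.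

**Step 8**
Reactants: 16 (bromomethyl)benzene; 17 bromo(prop-1-yn-1-yl)magnesium
Product: 18 (but-2-yn-1-yl)benzene
Conditions: CuBr·SMe2 (5 mol%), THF, 0 °C → rt
Reagents that add atoms: none
Why: Copper-catalysed substitution of a benzylic bromide by an alkynyl Grignard reagent (sp–sp3 coupling).

**Step 9**
Reactants: 15 methyl 2-[(3S,4R,6R)-6-[(2E)-3-iodo-2-methylprop-2-en-1-yl]-4,6-dimethyl-1,2-dioxan-3-yl]acetate; 18 (but-2-yn-1-yl)benzene
Product: 21 methyl 2-[(3S,4R,6R)-6-[(2E,4E)-2,4-dimethyl-6-phenylhexa-2,4-dien-1-yl]-4,6-dimethyl-1,2-dioxan-3-yl]acetate, via alkenylzirconocene 19 (not isolated), via alkenylzinc chloride 20 (not isolated)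
Conditions: 18, Cp2Zr(H)Cl, THF, 40 °C; ZnCl2, 0 °C; then 15, Pd(PPh3)4 (5 mol%), 0 °C → rt
Reagents that add atoms: none
Why: Syn hydrozirconation (Schwartz reagent, zirconium settling on the methyl-bearing carbon after equilibration) fixes the second trisubstituted alkene, and Zr→Zn transmetalation followed by Negishi coupling with the vinyl iodide proceeds with retention at both alkenes under neutral conditions that a hindered dialkyl peroxide and a methyl ester tolerate.

**Compound list**
1 | 3-methylcyclobutan-1-one | CC1CC(=O)C1 | starting material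
2 | methyl bromoacetate | COC(=O)CBr | starting material
3 | lithium (3R)-3-methylcyclobut-1-en-1-olate | [Li]OC1=C[C@H](C)C1 | intermediate
4 | methyl 2-[(1S,2R)-2-methyl-4-oxocyclobutyl]acetate | COC(=O)C[C@@H]1C(=O)C[C@H]1C | intermediate
5 | methyl 2-[(4R)-4-methyl-2-[(triethylsilyl)oxy]cyclobut-1-en-1-yl]acetate | COC(=O)CC1=C(O[Si](CC)(CC)CC)C[C@H]1C | intermediate
6 | methyl 2-[(1S,2R)-2-methyl-4-oxo-1-[(triethylsilyl)oxy]cyclobutyl]acetate | COC(=O)C[C@@]1(O[Si](CC)(CC)CC)C(=O)C[C@H]1C | intermediate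
7 | 3-bromoprop-1-yne | C#CCBr | starting material
8 | bromo(propa-1,2-dien-1-yl)zinc | C=C=C[Zn]Br | intermediate
9 | methyl 2-[(1S,2S,4R)-2-hydroxy-4-methyl-2-(prop-2-yn-1-yl)-1-[(triethylsilyl)oxy]cyclobutyl]acetate | COC(=O)C[C@@]1(O[Si](CC)(CC)CC)[C@@](O)(CC#C)C[C@H]1C | intermediate
10 | methyl 2-[(1S,2S,4R)-2-[(dimethylalumanyl)oxy]-2-[(2E)-3-(dimethylalumanyl)-2-methylprop-2-en-1-yl]-4-methyl-1-[(triethylsilyl)oxy]cyclobutyl]acetate | COC(=O)C[C@@]1(O[Si](CC)(CC)CC)[C@@](O[Al](C)C)(C/C(C)=C/[Al](C)C)C[C@H]1C | intermediate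
11 | methyl 2-[(1S,2S,4R)-2-hydroxy-2-[(2E)-3-iodo-2-methylprop-2-en-1-yl]-4-methyl-1-[(triethylsilyl)oxy]cyclobutyl]acetate | COC(=O)C[C@@]1(O[Si](CC)(CC)CC)[C@@](O)(C/C(C)=C/I)C[C@H]1C | intermediate
12 | methyl (4R,8E)-3-hydroperoxy-9-iodo-4,8-dimethyl-6-oxo-3-[(triethylsilyl)oxy]non-8-enoate (C3 epimers) | COC(=O)CC(OO)(O[Si](CC)(CC)CC)[C@H](C)CC(=O)C/C(C)=C/I | intermediate
13 | methyl 2-[(4R)-6-hydroxy-6-[(2E)-3-iodo-2-methylprop-2-en-1-yl]-4-methyl-3-[(triethylsilyl)oxy]-1,2-dioxan-3-yl]acetate (C3 and C6 epimers) | COC(=O)CC1(O[Si](CC)(CC)CC)OOC(O)(C/C(C)=C/I)C[C@H]1C | intermediate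
14 | methyl 2-[(4R,6R)-6-[(2E)-3-iodo-2-methylprop-2-en-1-yl]-4,6-dimethyl-3-[(triethylsilyl)oxy]-1,2-dioxan-3-yl]acetate (C3 epimers) | COC(=O)CC1(O[Si](CC)(CC)CC)OO[C@@](C)(C/C(C)=C/I)C[C@H]1C | intermediate
15 | methyl 2-[(3S,4R,6R)-6-[(2E)-3-iodo-2-methylprop-2-en-1-yl]-4,6-dimethyl-1,2-dioxan-3-yl]acetate | COC(=O)C[C@@H]1OO[C@@](C)(C/C(C)=C/I)C[C@H]1C | intermediate
16 | (bromomethyl)benzene | BrCc1ccccc1 | starting material
17 | bromo(prop-1-yn-1-yl)magnesium | CC#C[Mg]Br | starting material
18 | (but-2-yn-1-yl)benzene | CC#CCc1ccccc1 | intermediate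
19 | chlorobis(cyclopentadienyl)[(2E)-4-phenylbut-2-en-2-yl]zirconium | C/C(=C\Cc1ccccc1)[Zr](Cl)(C1C=CC=C1)C1C=CC=C1 | intermediate
20 | chloro[(2E)-4-phenylbut-2-en-2-yl]zinc | C/C(=C\Cc1ccccc1)[Zn]Cl | intermediate
21 | methyl 2-[(3S,4R,6R)-6-[(2E,4E)-2,4-dimethyl-6-phenylhexa-2,4-dien-1-yl]-4,6-dimethyl-1,2-dioxan-3-yl]acetate | COC(=O)C[C@@H]1OO[C@@](C)(C/C(C)=C/C(C)=C/Cc2ccccc2)C[C@H]1C | target

**Totals and risks**
Total steps: 9. Longest linear sequence: 8 (steps 1–7 and 9).

Step 6 (the new C-methylation) is the most likely to fail: the titanium reagent may cleave the O–O bond, attack the open-chain hydroperoxy ketone tautomer, or ionise C3 as well. The fallback uses known chemistry only, sets out from 11 and comes back at 15. Desilylation of 11 (Et3N·3HF) gives the cis-diol methyl 2-[(1S,2S,4R)-1,2-dihydroxy-2-[(2E)-3-iodo-2-methylprop-2-en-1-yl]-4-methylcyclobutyl]acetate F2. Periodate cleavage (NaIO4) opens it to the diketo ester methyl (4R,8E)-9-iodo-4,8-dimethyl-3,6-dioxonon-8-enoate F3. With the β-keto ester held as its sodium enolate (NaH), Wittig methylenation (Ph3P=CH2) of the C6 ketone gives methyl (4R,8E)-9-iodo-4,8-dimethyl-6-methylidene-3-oxonon-8-enoate F4. Isayama–Mukaiyama hydroperoxysilylation (Co(thd)2 cat., O2, Et3SiH) gives the tertiary silyl peroxide methyl (4R,8E)-9-iodo-4,6,8-trimethyl-3-oxo-6-[(triethylsilyl)peroxy]non-8-enoate F5 as both C6 epimers. HF·pyridine frees the hydroperoxide, which closes onto the C3 ketone to the peroxy-hemiketal methyl 2-[(4R)-3-hydroxy-6-[(2E)-3-iodo-2-methylprop-2-en-1-yl]-4,6-dimethyl-1,2-dioxan-3-yl]acetate F6. Et3SiH/TMSOTf as in step 7 then gives 15 together with its C6 epimer, which is removed by chromatography; C6 is not controlled on this path.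

Step 2 may fail on regiochemistry: enol silane formation towards C4 instead of the ester-bearing carbon, or silylation of the ester. The fallback sets out from 4 and comes back at 6. Aerobic hydroxylation of the thermodynamic enolate at the tertiary α-carbon (O2, Cs2CO3, P(OEt)3, DMSO, rt) gives the α-hydroxy ketone methyl 2-[(1S,2R)-1-hydroxy-2-methyl-4-oxocyclobutyl]acetate F1, which is silylated (Et3SiOTf, 2,6-lutidine) to 6.

Step 9 may fail through incomplete regiocontrol in the hydrozirconation, or through residual Zr–H or organozinc attacking the peroxide or the ester. The fallback sets out from 18 and comes back at 21. The alkenylzirconocene is quenched with Me3SnCl to the isolable stannane trimethyl[(2E)-4-phenylbut-2-en-2-yl]stannane F7, which is freed from its regioisomer and coupled with 15 under neutral Stille conditions (Pd2(dba)3, AsPh3, CuI, NMP, rt) to give 21.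

**Further compounds**
F1 | step 2 | methyl 2-[(1S,2R)-1-hydroxy-2-methyl-4-oxocyclobutyl]acetate | COC(=O)C[C@@]1(O)C(=O)C[C@H]1C
F2 | step 6 | methyl 2-[(1S,2S,4R)-1,2-dihydroxy-2-[(2E)-3-iodo-2-methylprop-2-en-1-yl]-4-methylcyclobutyl]acetate | COC(=O)C[C@@]1(O)[C@@](O)(C/C(C)=C/I)C[C@H]1C
F3 | step 6 | methyl (4R,8E)-9-iodo-4,8-dimethyl-3,6-dioxonon-8-enoate | COC(=O)CC(=O)[C@H](C)CC(=O)C/C(C)=C/I
F4 | step 6 | methyl (4R,8E)-9-iodo-4,8-dimethyl-6-methylidene-3-oxonon-8-enoate | COC(=O)CC(=O)[C@H](C)CC(=C)C/C(C)=C/I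
F5 | step 6 | methyl (4R,8E)-9-iodo-4,6,8-trimethyl-3-oxo-6-[(triethylsilyl)peroxy]non-8-enoate | COC(=O)CC(=O)[C@H](C)CC(C)(OO[Si](CC)(CC)CC)C/C(C)=C/I
F6 | step 6 | methyl 2-[(4R)-3-hydroxy-6-[(2E)-3-iodo-2-methylprop-2-en-1-yl]-4,6-dimethyl-1,2-dioxan-3-yl]acetate | COC(=O)CC1(O)OOC(C)(C/C(C)=C/I)C[C@H]1C
F7 | step 9 | trimethyl[(2E)-4-phenylbut-2-en-2-yl]stannane | C/C(=C\Cc1ccccc1)[Sn](C)(C)C
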